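The route rests on cutting the bond between the central guaiacyl ring and the exocyclic CH2 on lactone C4. This CH2 lies gamma to the lactone carbonyl C2. A temporary C3–CH2 bond, a cyclopropane fused to the butyrolactone ring and made from (S)-epichlorohydrin, therefore turns it into a homo-Michael acceptor that already stores C4. The dihydrobenzofuran half is carried on C3 as the benzylic ester that supplies the second acceptor. In one operation the copper-catalysed aryl Grignard reagent of the silylated diarylpropanediol half opens the three-membered ring, joins both halves and unveils the C3 enolate position. Palladium later shifts the ester benzyl group to C3 with loss of CO2.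

Key step: step 16

Assumption: the lactone (O1, C2 = carbonyl, C3, C4, C5) is taken as drawn, (3S,4S), the mirror-image series of (−)-matairesinol, hence (S)-epichlorohydrin. TBS = tert-butyldimethylsilyl, TBSO = its ether. C3 of 32 is a labile β-dicarbonyl centre and is drawn as the more stable trans epimer.

Step 1
Reactants: 1 2-allyl-6-methoxyphenol
Product: 2 2-allyl-4-bromo-6-methoxyphenol
Conditions: NBS (1.0 equiv), MeCN, −10 °C
Reagents that add atoms: N-bromosuccinimide, O=C1CCC(=O)N1Br
Why: Electrophilic aromatic bromination, in which the free phenol directs to its only open ortho/para site (C4, para) and the activated ring should react faster than the allyl group at low temperature.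

Step 2
Reactants: 2 2-allyl-4-bromo-6-methoxyphenol
Product: 3 (2-allyl-4-bromo-6-methoxyphenoxy)(tert-butyl)dimethylsilane
Conditions: TBSCl, imidazole, DMF, rt
Reagents that add atoms: tert-butyldimethylsilyl chloride, CC(C)(C)[Si](C)(C)Cl
Why: Standard silyl ether formation masks the phenol for the oxidation, enolate and organometallic steps.

Step 3
Reactants: 3 (2-allyl-4-bromo-6-methoxyphenoxy)(tert-butyl)dimethylsilane
Product: 5 2-[5-bromo-3-methoxy-2-(TBSO)phenyl]acetaldehyde, via secondary ozonide 4 (not isolated)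
Conditions: O3, CH2Cl2, −78 °C (indicator end point); then PPh3, −78 °C → rt
Reagents that add atoms: ozone, [O-][O+]=O
Why: Ozonolysis (Criegee mechanism) with reductive work-up cleaves the terminal alkene, which should react much faster than the brominated arene.

Step 4
Reactants: 5 2-[5-bromo-3-methoxy-2-(TBSO)phenyl]acetaldehyde
Product: 6 2-[5-bromo-3-methoxy-2-(TBSO)phenyl]acetic acid
Conditions: NaClO2, NaH2PO4, 2-methyl-2-butene, t-BuOH/H2O, 0 °C → rt
Reagents that add atoms: sodium chlorite, [Na+].[O-]Cl=O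
Why: The Pinnick oxidation converts the sensitive arylacetaldehyde into the acid under buffered conditions that spare the aryl silyl ether and the electron-rich ring.

Step 5
Reactants: 6 2-[5-bromo-3-methoxy-2-(TBSO)phenyl]acetic acid; 7 (S)-4-benzyloxazolidin-2-one
Product: 9 (S)-4-benzyl-3-{2-[5-bromo-3-methoxy-2-(TBSO)phenyl]acetyl}oxazolidin-2-one, via mixed pivalic anhydride 8 (not isolated)
Conditions: PivCl, Et3N, THF, −20 °C; then 7, LiCl, rt
Reagents that add atoms: none
Why: N-Acylation of the oxazolidinone by the mixed-anhydride/LiCl method, in which the hindered pivaloyl carbonyl directs attack to the arylacetyl carbonyl.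

Step 6
Reactants: 10 vanillin
Product: 11 4-(TBSO)-3-methoxybenzaldehyde
Conditions: TBSCl, imidazole, DMF, rt
Reagents that add atoms: tert-butyldimethylsilyl chloride, CC(C)(C)[Si](C)(C)Cl
Why: Standard silyl ether formation gives the non-enolisable aldehyde partner without an acidic proton.

Step 7
Reactants: 9 (S)-4-benzyl-3-{2-[5-bromo-3-methoxy-2-(TBSO)phenyl]acetyl}oxazolidin-2-one; 11 4-(TBSO)-3-methoxybenzaldehyde
Product: 13 (S)-4-benzyl-3-{(2R,3S)-2-[5-bromo-3-methoxy-2-(TBSO)phenyl]-3-hydroxy-3-[3-methoxy-4-(TBSO)phenyl]propanoyl}oxazolidin-2-one, via O-TMS aldol ether 12 (not isolated)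
Conditions: MgCl2 (20 mol %), Et3N, TMSCl, EtOAc, rt; then MeOH, cat. TFA, 0 °C
Reagents that add atoms: none
Why: Evans magnesium halide-catalysed anti-aldol reaction, in which soft enolisation gives the Mg-chelated Z-enolate, the face opposite the auxiliary benzyl group adds to the aldehyde through a boat-like transition state to set C2 (R) and C3 (S), and silylation of the aldolate makes the addition irreversible.

Step 8
Reactants: 13 anti-aldol imide
Product: 14 (1S,2S)-2-[5-bromo-3-methoxy-2-(TBSO)phenyl]-1-[3-methoxy-4-(TBSO)phenyl]propane-1,3-diol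
Conditions: LiBH4, THF, H2O (1 equiv), 0 °C
Reagents that add atoms: none
Why: Reductive cleavage of the N-acyloxazolidinone with LiBH4 attacks the exocyclic carbonyl and leaves both stereocentres and the aryl bromide untouched, and any O-to-O silyl shift would be harmless because steps 9 and 10 level all oxygen positions.

Step 9
Reactants: 14 (1S,2S)-diol
Product: 15 (1S,2S)-2-[5-bromo-3-methoxy-2-(TBSO)phenyl]-1-[3-methoxy-4-(TBSO)phenyl]-1,3-bis(TBSO)propane
Conditions: TBSOTf, 2,6-lutidine, CH2Cl2, −20 → 0 °C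
Reagents that add atoms: tert-butyldimethylsilyl triflate, CC(C)(C)[Si](C)(C)OS(=O)(=O)C(F)(F)F
Why: Silyl ether formation with the reactive triflate caps the hindered benzylic and the primary hydroxyl groups, so that 15 carries no acidic proton for the metalation of step 16.

Step 10
Reactants: 14 (1S,2S)-diol
Product: 17 [(2R,3S)-5-bromo-2-(4-hydroxy-3-methoxyphenyl)-7-methoxy-2,3-dihydrobenzofuran-3-yl]methanol, via free tetraol 16 (not isolated)
Conditions: TBAF (2.2 equiv), THF, 0 °C; then 2 M aq HCl/dioxane, rt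
Reagents that add atoms: none
Why: Fluoride frees both phenols and acid then ionises the 4-hydroxybenzylic alcohol to a quinone-methide-type cation that the ortho phenol captures (acid-catalysed phenylcoumaran formation from a 1,2-diarylpropane-1,3-diol), the reversible closure placing the new C2 aryl group trans to the C3 hydroxymethyl group fixed in step 7, i.e. (2R,3S).

Step 11
Reactants: 17 dihydrobenzofuran phenol alcohol
Product: 18 (2R,3S)-5-bromo-7-methoxy-2-[3-methoxy-4-(TBSO)phenyl]-3-(TBSO-methyl)-2,3-dihydrobenzofuran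
Conditions: TBSCl (2.5 equiv), imidazole, DMF, rt
Reagents that add atoms: tert-butyldimethylsilyl chloride, CC(C)(C)[Si](C)(C)Cl
Why: Standard silyl ether formation caps the phenol and the primary alcohol in one operation.

Step 12
Reactants: 18 bis-TBS bromodihydrobenzofuran
Product: 21 {(2R,3S)-7-methoxy-2-[3-methoxy-4-(TBSO)phenyl]-3-(TBSO-methyl)-2,3-dihydrobenzofuran-5-yl}methanol, via aryllithium 19 (not isolated), via aldehyde 20 (not isolated)
Conditions: n-BuLi, THF, −78 °C; DMF, −78 → 0 °C; then MeOH, NaBH4, 0 °C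
Reagents that add atoms: N,N-dimethylformamide, CN(C)C=O
Why: Bromine–lithium exchange, Bouveault-type formylation and in-flask borohydride reduction install the benzylic CH2OH at C5 faster than any deprotonation of the ring C2–H at −78 °C.

Step 13
Reactants: 22 (S)-epichlorohydrin; 23 diethyl malonate
Product: 25 ethyl (1R,5S)-2-oxo-3-oxabicyclo[3.1.0]hexane-1-carboxylate, via glycidylmalonate 24 (not isolated)
Conditions: NaOEt, EtOH, 0 °C → reflux
Reagents that add atoms: none
Why: Tandem malonate alkylation, in which the anion opens the epoxide at CH2, the alkoxide re-closes to 24, 3-exo-tet attack inverts the epoxide CH and the freed alkoxide lactonises on the cis ester, so that the centre of 22 becomes C5 (S) and fixes C1 (R).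

Step 14
Reactants: 25 ethyl (1R,5S)-2-oxo-3-oxabicyclo[3.1.0]hexane-1-carboxylate
Product: 27 (1R,5S)-2-oxo-3-oxabicyclo[3.1.0]hexane-1-carboxylic acid, via disodium dicarboxylate 26 (not isolated)
Conditions: NaOH (2.2 equiv), H2O/EtOH, rt; then HCl to pH 1
Reagents that add atoms: sodium hydroxide, [Na+].[OH-]
Why: Saponification followed by acid-induced relactonisation, in which the hydroxymethyl group can reach only the cis carboxyl group and so regenerates the same (1R,5S) bicycle.

Step 15
Reactants: 21 dihydrobenzofuran-5-ylmethanol; 27 (1R,5S)-2-oxo-3-oxabicyclo[3.1.0]hexane-1-carboxylic acid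
Product: 28 {(2R,3S)-7-methoxy-2-[3-methoxy-4-(TBSO)phenyl]-3-(TBSO-methyl)-2,3-dihydrobenzofuran-5-yl}methyl (1S,5S)-2-oxo-3-oxabicyclo[3.1.0]hexane-1-carboxylate
Conditions: EDC·HCl, DMAP (10 mol %), CH2Cl2, 0 °C → rt
Reagents that add atoms: none
Why: Steglich-type esterification of an acid without α-hydrogen (no ketene, no decarboxylation), after which the ester from any minor enantiomer of 27 is a separable diastereomer.

Step 16
Reactants: 15 tetrakis-TBS aryl bromide; 28 cyclopropane-fused lactone ester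
Product: 32 dihydrobenzofuran-5-ylmethyl (3S,4S)-4-(arylmethyl)-2-oxotetrahydrofuran-3-carboxylate (aryl = ring of 15 in place of Br), via aryllithium 29 (not isolated), via arylmagnesium bromide 30 (not isolated), via magnesium enolate 31 (not isolated)
Conditions: 15 (1.3 equiv), t-BuLi (2 equiv per 15), Et2O, −78 °C; MgBr2·OEt2, −78 → 0 °C; CuI (20 mol %), then 28 in THF, −40 → −10 °C; aq NH4Cl
Reagents that add atoms: none
Why: Bromine–lithium exchange and transmetalation give Grignard reagent 30, which with CuI forms an arylcuprate that attacks the unsubstituted cyclopropane carbon C6 of 28 in an SN2-like homoconjugate addition, breaking the C1–C6 bond that overlaps with both carbonyl π systems and releasing the doubly stabilised enolate 31. The closest known reaction type is the copper-catalysed Grignard opening of 2-oxo-3-oxabicyclo[3.1.0]hexane-1-carboxylates to 4-substituted 2-oxotetrahydrofuran-3-carboxylates. No ring is closed: the temporary three-membered ring is opened and the γ-lactone stays intact. No bond to C5 of 28 is touched, so it becomes lactone C4 with its (S) configuration, while C3 arises as a labile β-dicarbonyl centre that settles trans and is reset in step 17. The step needs attack at the CH2 carbon C6 rather than at the ring-fusion CH C5 or at either carbonyl group; the first is secured by primary versus secondary substitution, the second by the soft cuprate at low temperature together with strain release and double activation. Compound 28 has no acidic C–H and every hydroxyl group of both halves is silylated.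

Step 17
Reactants: 32 coupled lactone ester
Product: 34 hexakis-O-TBS ether of the target with (3S,4S)-trans lactone, via quaternary lactone acid 33 (not isolated)
Conditions: CpPd(η3-C3H5) (10 mol %), dppf (11 mol %), toluene, 110 °C; then DBU (0.3 equiv), 60 °C
Reagents that add atoms: none
Why: Proposed new method: Pd(0) should ionise the electron-rich 4-alkoxybenzylic ester (both positions ortho to its CH2 are unsubstituted) to an η3-benzylpalladium carboxylate; a proton shift from the acidic C3–H then gives the malonate-type enolate, which attacks the benzyl carbon on the lactone face anti to the C4 substituent to give acid 33; 33 loses CO2 at 110 °C, and DBU funnels any cis epimer formed on ketonisation to the more stable trans (3S,4S) lactone; the closest known reaction types are the palladium-catalysed decarboxylative benzylation of benzyl β-keto esters and the palladium-catalysed benzylation of malonates by benzylic esters, neither shown on an α-carboxy lactone.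

Step 18
Reactants: 34 hexakis-O-TBS ether of the target
Product: 35 target CNP0199264.1
Conditions: TBAF (9 equiv), AcOH (9 equiv), THF, 0 °C → rt
Reagents that add atoms: none
Why: Fluoride-mediated global desilylation, buffered with acetic acid so that neither quinone methide formation, nor acid-induced cyclisation of the 4-hydroxybenzylic alcohol onto the neighbouring phenol, nor lactone damage should intervene.

Compound list
1 | 2-allyl-6-methoxyphenol | C=CCc1cccc(OC)c1O | starting material
2 | 2-allyl-4-bromo-6-methoxyphenol | C=CCc1cc(Br)cc(OC)c1O | intermediate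
3 | (2-allyl-4-bromo-6-methoxyphenoxy)(tert-butyl)dimethylsilane | C=CCc1cc(Br)cc(OC)c1O[Si](C)(C)C(C)(C)C | intermediate
4 | 3-[5-bromo-3-methoxy-2-(TBSO)benzyl]-1,2,4-trioxolane (secondary ozonide) | C1OOC(Cc2cc(Br)cc(OC)c2O[Si](C)(C)C(C)(C)C)O1 | intermediate
5 | 2-[5-bromo-3-methoxy-2-(TBSO)phenyl]acetaldehyde | O=CCc1cc(Br)cc(OC)c1O[Si](C)(C)C(C)(C)C | intermediate
6 | 2-[5-bromo-3-methoxy-2-(TBSO)phenyl]acetic acid | OC(=O)Cc1cc(Br)cc(OC)c1O[Si](C)(C)C(C)(C)C | intermediate
7 | (S)-4-benzyloxazolidin-2-one | O=C1N[C@@H](Cc2ccccc2)CO1 | starting material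
8 | mixed anhydride of 6 and pivalic acid | CC(C)(C)C(=O)OC(=O)Cc1cc(Br)cc(OC)c1O[Si](C)(C)C(C)(C)C | intermediate
9 | (S)-4-benzyl-3-{2-[5-bromo-3-methoxy-2-(TBSO)phenyl]acetyl}oxazolidin-2-one | O=C1OC[C@H](Cc2ccccc2)N1C(=O)Cc1cc(Br)cc(OC)c1O[Si](C)(C)C(C)(C)C | intermediate
10 | vanillin | COc1cc(C=O)ccc1O | starting material
11 | 4-(TBSO)-3-methoxybenzaldehyde | COc1cc(C=O)ccc1O[Si](C)(C)C(C)(C)C | intermediate
12 | O-trimethylsilyl ether of anti-aldol imide 13 | COc1cc([C@@H](O[Si](C)(C)C)[C@H](C(=O)N2[C@@H](Cc3ccccc3)COC2=O)c2cc(Br)cc(OC)c2O[Si](C)(C)C(C)(C)C)ccc1O[Si](C)(C)C(C)(C)C | intermediate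
13 | (S)-4-benzyl-3-{(2R,3S)-2-[5-bromo-3-methoxy-2-(TBSO)phenyl]-3-hydroxy-3-[3-methoxy-4-(TBSO)phenyl]propanoyl}oxazolidin-2-one | COc1cc([C@@H](O)[C@H](C(=O)N2[C@@H](Cc3ccccc3)COC2=O)c2cc(Br)cc(OC)c2O[Si](C)(C)C(C)(C)C)ccc1O[Si](C)(C)C(C)(C)C | intermediate
14 | (1S,2S)-2-[5-bromo-3-methoxy-2-(TBSO)phenyl]-1-[3-methoxy-4-(TBSO)phenyl]propane-1,3-diol | COc1cc([C@@H](O)[C@H](CO)c2cc(Br)cc(OC)c2O[Si](C)(C)C(C)(C)C)ccc1O[Si](C)(C)C(C)(C)C | intermediate
15 | (1S,2S)-2-[5-bromo-3-methoxy-2-(TBSO)phenyl]-1-[3-methoxy-4-(TBSO)phenyl]-1,3-bis(TBSO)propane | COc1cc([C@@H](O[Si](C)(C)C(C)(C)C)[C@H](CO[Si](C)(C)C(C)(C)C)c2cc(Br)cc(OC)c2O[Si](C)(C)C(C)(C)C)ccc1O[Si](C)(C)C(C)(C)C | intermediate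
16 | (1S,2S)-2-(5-bromo-2-hydroxy-3-methoxyphenyl)-1-(4-hydroxy-3-methoxyphenyl)propane-1,3-diol | COc1cc([C@@H](O)[C@H](CO)c2cc(Br)cc(OC)c2O)ccc1O | intermediate
17 | [(2R,3S)-5-bromo-2-(4-hydroxy-3-methoxyphenyl)-7-methoxy-2,3-dihydrobenzofuran-3-yl]methanol | Brc1cc(OC)c2c(c1)[C@@H](CO)[C@H](c1ccc(O)c(OC)c1)O2 | intermediate
18 | (2R,3S)-5-bromo-7-methoxy-2-[3-methoxy-4-(TBSO)phenyl]-3-(TBSO-methyl)-2,3-dihydrobenzofuran | Brc1cc(OC)c2c(c1)[C@@H](CO[Si](C)(C)C(C)(C)C)[C@H](c1ccc(O[Si](C)(C)C(C)(C)C)c(OC)c1)O2 | intermediate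
19 | 5-lithio analogue of 18 | [Li]c1cc(OC)c2c(c1)[C@@H](CO[Si](C)(C)C(C)(C)C)[C@H](c1ccc(O[Si](C)(C)C(C)(C)C)c(OC)c1)O2 | intermediate
20 | 5-carbaldehyde analogue of 18 | O=Cc1cc(OC)c2c(c1)[C@@H](CO[Si](C)(C)C(C)(C)C)[C@H](c1ccc(O[Si](C)(C)C(C)(C)C)c(OC)c1)O2 | intermediate
21 | {(2R,3S)-7-methoxy-2-[3-methoxy-4-(TBSO)phenyl]-3-(TBSO-methyl)-2,3-dihydrobenzofuran-5-yl}methanol | OCc1cc(OC)c2c(c1)[C@@H](CO[Si](C)(C)C(C)(C)C)[C@H](c1ccc(O[Si](C)(C)C(C)(C)C)c(OC)c1)O2 | intermediate
22 | (S)-epichlorohydrin | ClC[C@@H]1CO1 | starting material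
23 | diethyl malonate | CCOC(=O)CC(=O)OCC | starting material
24 | diethyl (S)-2-(oxiran-2-ylmethyl)malonate | CCOC(=O)C(C[C@H]1CO1)C(=O)OCC | intermediate
25 | ethyl (1R,5S)-2-oxo-3-oxabicyclo[3.1.0]hexane-1-carboxylate | CCOC(=O)[C@@]12C[C@@H]1COC2=O | intermediate
26 | disodium (S)-2-(hydroxymethyl)cyclopropane-1,1-dicarboxylate | [Na+].[Na+].OC[C@H]1CC1(C(=O)[O-])C(=O)[O-] | intermediate
27 | (1R,5S)-2-oxo-3-oxabicyclo[3.1.0]hexane-1-carboxylic acid | OC(=O)[C@@]12C[C@@H]1COC2=O | intermediate
28 | ester of 21 and 27 | O=C(OCc1cc(OC)c2c(c1)[C@@H](CO[Si](C)(C)C(C)(C)C)[C@H](c1ccc(O[Si](C)(C)C(C)(C)C)c(OC)c1)O2)[C@@]12C[C@@H]1COC2=O | intermediate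
29 | aryllithium from 15 (Li in place of Br) | COc1cc([C@@H](O[Si](C)(C)C(C)(C)C)[C@H](CO[Si](C)(C)C(C)(C)C)c2cc([Li])cc(OC)c2O[Si](C)(C)C(C)(C)C)ccc1O[Si](C)(C)C(C)(C)C | intermediate
30 | arylmagnesium bromide from 15 | COc1cc([C@@H](O[Si](C)(C)C(C)(C)C)[C@H](CO[Si](C)(C)C(C)(C)C)c2cc([Mg]Br)cc(OC)c2O[Si](C)(C)C(C)(C)C)ccc1O[Si](C)(C)C(C)(C)C | intermediate
31 | bromomagnesium enolate of 32, (4S) | COc1cc([C@@H](O[Si](C)(C)C(C)(C)C)[C@H](CO[Si](C)(C)C(C)(C)C)c2cc(C[C@@H]3COC(O[Mg]Br)=C3C(=O)OCc3cc(OC)c4c(c3)[C@@H](CO[Si](C)(C)C(C)(C)C)[C@H](c3ccc(O[Si](C)(C)C(C)(C)C)c(OC)c3)O4)cc(OC)c2O[Si](C)(C)C(C)(C)C)ccc1O[Si](C)(C)C(C)(C)C | intermediate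
32 | dihydrobenzofuran-5-ylmethyl (3S,4S)-4-(arylmethyl)-2-oxotetrahydrofuran-3-carboxylate, all six hydroxyl groups as TBS ethers | COc1cc([C@@H](O[Si](C)(C)C(C)(C)C)[C@H](CO[Si](C)(C)C(C)(C)C)c2cc(C[C@@H]3COC(=O)[C@H]3C(=O)OCc3cc(OC)c4c(c3)[C@@H](CO[Si](C)(C)C(C)(C)C)[C@H](c3ccc(O[Si](C)(C)C(C)(C)C)c(OC)c3)O4)cc(OC)c2O[Si](C)(C)C(C)(C)C)ccc1O[Si](C)(C)C(C)(C)C | intermediate
33 | (3S,4S)-3-(dihydrobenzofuran-5-ylmethyl)-4-(arylmethyl)-2-oxotetrahydrofuran-3-carboxylic acid, the two benzylic groups trans | COc1cc([C@@H](O[Si](C)(C)C(C)(C)C)[C@H](CO[Si](C)(C)C(C)(C)C)c2cc(C[C@@H]3COC(=O)[C@@]3(C(=O)O)Cc3cc(OC)c4c(c3)[C@@H](CO[Si](C)(C)C(C)(C)C)[C@H](c3ccc(O[Si](C)(C)C(C)(C)C)c(OC)c3)O4)cc(OC)c2O[Si](C)(C)C(C)(C)C)ccc1O[Si](C)(C)C(C)(C)C | intermediate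
34 | hexakis-O-TBS ether of the target | COc1cc([C@@H](O[Si](C)(C)C(C)(C)C)[C@H](CO[Si](C)(C)C(C)(C)C)c2cc(C[C@@H]3COC(=O)[C@H]3Cc3cc(OC)c4c(c3)[C@@H](CO[Si](C)(C)C(C)(C)C)[C@H](c3ccc(O[Si](C)(C)C(C)(C)C)c(OC)c3)O4)cc(OC)c2O[Si](C)(C)C(C)(C)C)ccc1O[Si](C)(C)C(C)(C)C | intermediate
35 | CNP0199264.1 | COc1cc([C@@H](O)[C@H](CO)c2cc(C[C@@H]3COC(=O)[C@H]3Cc3cc(OC)c4c(c3)[C@@H](CO)[C@H](c3ccc(O)c(OC)c3)O4)cc(OC)c2O)ccc1O | target

Total step count: 18. Longest linear sequence: 14 steps (1–5, 7, 8, 10–12, 15–18).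

Steps most likely to fail

1. Step 17 (Proposed new method). Ionisation of the benzylic ester may be too slow. Proton transfer between substrate molecules may also lead to decarboxylative protonation and scrambling of the benzyl group. The fallback uses known chemistry, sets out from 32 and comes back at 34. Hydrogenolysis of the benzylic ester (H2, Pd/C, EtOAc) should give trans-(4S)-lactone-3-carboxylic acid F1. This loses CO2 in toluene at 110 °C to give (S)-4-(arylmethyl)butyrolactone F2. Alcohol 21 is turned by the Appel reaction (CBr4, PPh3, CH2Cl2, 0 °C) into benzylic bromide F3. The classical alkylation of the lithium enolate of F2 (LiHMDS, THF, −78 °C) with F3, anti to the C4 substituent, should then give 34. The ester-bound dihydrobenzofuran unit is sacrificed in this variant.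

2. Step 16. Aryl transfer from copper may be slow for the bulky, electron-rich aryl group. In that case 1,2-addition to the lactone or ester carbonyl, or loss of the activated benzylic ester, could compete. The fallback sets out from 15 and 25 and comes back at 32. Grignard reagent 30 is added under CuI to the small ethyl ester 25, the substrate class for which this opening is established, to give ethyl trans-(4S)-4-(arylmethyl)-2-oxotetrahydrofuran-3-carboxylate F4. The dihydrobenzofuran half is then grafted on by neutral transesterification with 21 (tetrabutyldistannoxane catalyst, toluene, reflux, removal of ethanol).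

3. Step 7. The ortho-silyloxy group may slow the addition or erode the facial selectivity at the aldehyde, giving a mixture of epimers at the carbinol carbon, while the auxiliary still fixes the aryl-bearing carbon. The fallback sets out from 14 as the epimer mixture and comes back at 14 as the single anti isomer. Ketalisation with 2,2-dimethoxypropane and camphorsulfonic acid in CH2Cl2, prolonged or assisted by catalytic BF3·OEt2, should equilibrate the benzylic C–O bond through the stabilised 4-silyloxybenzyl cation. This is the process known from the acid epimerisation of furofuran lignans. It should lead to the diequatorial (4S,5S)-4,5-diaryl-2,2-dimethyl-1,3-dioxane F5, which corresponds to the anti diol. Mild hydrolysis (80 % AcOH, 40 °C) then returns 14. Step 10 accepts either epimer, so only the material for step 9 needs this correction.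

Further compounds
F1 | step 17 | trans-(4S)-4-(arylmethyl)-2-oxotetrahydrofuran-3-carboxylic acid (aryl = tetrakis-TBS diarylpropane unit) | COc1cc([C@@H](O[Si](C)(C)C(C)(C)C)[C@H](CO[Si](C)(C)C(C)(C)C)c2cc(C[C@@H]3COC(=O)[C@H]3C(=O)O)cc(OC)c2O[Si](C)(C)C(C)(C)C)ccc1O[Si](C)(C)C(C)(C)C
F2 | step 17 | (S)-4-(arylmethyl)dihydrofuran-2(3H)-one (aryl = tetrakis-TBS diarylpropane unit) | COc1cc([C@@H](O[Si](C)(C)C(C)(C)C)[C@H](CO[Si](C)(C)C(C)(C)C)c2cc(C[C@@H]3COC(=O)C3)cc(OC)c2O[Si](C)(C)C(C)(C)C)ccc1O[Si](C)(C)C(C)(C)C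
F3 | step 17 | (2R,3S)-5-(bromomethyl)-7-methoxy-2-[3-methoxy-4-(TBSO)phenyl]-3-(TBSO-methyl)-2,3-dihydrobenzofuran | BrCc1cc(OC)c2c(c1)[C@@H](CO[Si](C)(C)C(C)(C)C)[C@H](c1ccc(O[Si](C)(C)C(C)(C)C)c(OC)c1)O2
F4 | step 16 | ethyl trans-(4S)-4-(arylmethyl)-2-oxotetrahydrofuran-3-carboxylate (aryl = tetrakis-TBS diarylpropane unit) | COc1cc([C@@H](O[Si](C)(C)C(C)(C)C)[C@H](CO[Si](C)(C)C(C)(C)C)c2cc(C[C@@H]3COC(=O)[C@H]3C(=O)OCC)cc(OC)c2O[Si](C)(C)C(C)(C)C)ccc1O[Si](C)(C)C(C)(C)C
F5 | step 7 | (4S,5S)-5-[5-bromo-3-methoxy-2-(TBSO)phenyl]-4-[3-methoxy-4-(TBSO)phenyl]-2,2-dimethyl-1,3-dioxane | COc1cc([C@H]2OC(C)(C)OC[C@@H]2c3cc(Br)cc(OC)c3O[Si](C)(C)C(C)(C)C)ccc1O[Si](C)(C)C(C)(C)C
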